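(The data stem from a simulated flask on assumed constants, and the scatter is random.)

**The choice.** Temperature is the choice before me: alder, oak, elm and larch differ in the bath, and I must say which one earns the run, with target counted at the end of 3.0 min.

| setting | spring | dawn | alder | oak | elm | larch |
|---|---|---|---|---|---|---|
| substrate | 0.025 M | 0.10 M | 0.050 M | 0.050 M | 0.050 M | 0.050 M |
| first nucleophile | 0.050 M | 0.050 M | 0.0500 M | 0.0500 M | 0.0500 M | 0.0500 M |
| second nucleophile | 0.15 M | 0.15 M | 0.150 M | 0.150 M | 0.150 M | 0.150 M |
| capture agent | 0.015 M | 0.015 M | 0.0150 M | 0.0150 M | 0.0150 M | 0.0150 M |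
| temperature | −15 °C | 35 °C | 80 °C | 50 °C | 20 °C | −10 °C |
| remark | run made earlier | run made earlier |  |  |  |  |
| time |  |  | 3.0 min | 3.0 min | 3.0 min | 3.0 min |

| run | time / min | target / % | substrate / % |
|---|---|---|---|
| spring | 60.0 | 0.1 | 99.9 |
| spring | 120 | 0.6 | 99.6 |
| spring | 180 | 0.2 | 99.0 |
| spring | 240 | 0.7 | 98.8 |
| spring | 300 | 1.1 | 98.6 |
| spring | 360 | 1.1 | 98.4 |
| spring | 480 | 1.6 | 98.1 |
| dawn | 2.50 | 10.8 | 83.8 |
| dawn | 4.00 | 17.0 | 75.6 |
| dawn | 6.00 | 23.2 | 66.2 |
| dawn | 10.0 | 32.3 | 50.5 |
| dawn | 15.0 | 39.1 | 36.6 |
| dawn | 25.0 | 44.2 | 19.0 |
| dawn | 40.0 | 45.0 | 7.7 |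

(standard deviation of a reading: 0.3 percentage points)

1. the flask with the highest amount of target, in percent of the substrate charged ("all alike" if they lie within 1.5 percentage points) (alder / oak / elm / larch / all alike)
2. final target, as a percentage of the substrate charged, in alder
3. final target, as a percentage of the substrate charged, in oak
4. final target, as a percentage of the substrate charged, in elm
5. final target, as a percentage of the substrate charged, in larch

- the earlier runs were read with a standard deviation of 0.3 percentage points
- candidate steps: substrate <-> open intermediate; first nucleophile + open intermediate <-> target; second nucleophile + open intermediate -> other capture product; open intermediate + capture agent -> trapped intermediate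

**The clock.** In the dawn run, first-order loss of substrate reads 0.0683 /min up to 10.0 min and 0.0641 /min up to 40.0 min, although by then target has taken 90.0% of the first nucleophile charged, so I read the opening of substrate as the rate-limiting step, whose rate law integrates to a plain exponential. The spring run lost 1.90% of its substrate in 480 min, a rough reading given the scatter of 0.3 percentage points, which gives 4.00 × 10⁻⁵ /min, and the two constants give an activation energy of 98.5 kJ/mol. For oak this makes 1.70 min: this is the opening half-life, the time in which first-order opening alone would reduce the substrate by a factor of two at a given temperature.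

**My reckoning.** In oak, 3.0 min against that half-life leaves 29.5% of the substrate. The earliest dawn reading sends 66.7% of the lost substrate to target, so oak should hold 47.0%. Elm has a half-life of 72.5 min and should hold 1.89%, while larch, at 121 h, barely starts. Alder's half-life is 0.0758 min, but target forms by a reversible step and other capture product by a one-way step, and 39.6 half-lives give target time to drain. I give alder no number and commit to oak.

**The forecast.** The forecast also names oak, with 15% in alder, 38% in oak, 2.1% in elm and 0.02% in larch, and adds: “The alder value is very uncertain.”

**The result.** The simulation puts most target in oak: 16.4% in alder, 44.0% in oak, 1.99% in elm and 0.00883% in larch.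

    substrate ⇌ open intermediate (K = 0.0194, k = 0.164 /s, Ea = 99.0 kJ/mol, ΔH = −52.0 kJ/mol)
    first nucleophile + open intermediate ⇌ target (K = 640 /M, k = 26.0 /M/s, Ea = 48.0 kJ/mol, ΔH = −74.0 kJ/mol)
    second nucleophile + open intermediate → other capture product (k = 2.48 /M/s, Ea = 46.0 kJ/mol)
    open intermediate + capture agent → trapped intermediate (k = 0.130 /M/s, Ea = 61.0 kJ/mol)
    (constants at 80 °C)

In oak, the opening half-life of 1.70 min promised 29.5% of the substrate left at 3.00 min, and the flask holds 36.1%, beside 18.9% of other capture product. In larch, the half-life reckoned as 121 h stands against a forward half-life of substrate of 120 h, and target at 3.00 min is 0.00883%.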